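Cuts: first the ester C–O bond at C1' (giving shikonin and 3-acetoxy-3-methylbutanoic acid), then the second quinone oxygen (back to a 1-naphthol and its oxygen-bridged isomer), and last the two ring-fusion bonds C1–C8a and C4–C4a together.
Enabling feature: ring B (C1–C4, side chain on C2) is attached to ring A only through the adjacent carbons C4a and C8a. These sit between the equivalent oxygens on C5 and C8, so ring A can act as a symmetrical 3,6-dialkoxybenzyne and ring B as a 3-substituted furan, with no regiochemical question.
Forward: ring A is bought as bromohydroquinone and the side chain is joined to 3-bromofuran by Weinreb acylation. Ring B closes in the aryne–furan [4+2] step; the oxygen bridge becomes one quinone oxygen and a Teuber oxidation supplies the other.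
Stereochemistry: the only stereocentre, C1' (R), comes from reagent-controlled reduction of the furyl ketone with (+)-Ipc2BCl and is carried on as a silyl ether. The bridgehead centres of the cycloadduct are transient.
Endgame: dilute acid frees the three hydroxyls, and the hydrogen-bonded peri phenols allow selective Steglich acylation of the C1' alcohol.

Key step: step 6

Remark: naphthoquinone numbering is used (side chain on C2, carbinol carbon C1'), and nBuLi and LiN(iPr)2 are taken as commercial solutions.

Step 1
Reactants: 1 bromohydroquinone (2-bromobenzene-1,4-diol)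
Product: 2 2-bromo-1,4-bis(methoxymethoxy)benzene
Conditions: MeOCH2Cl (2.5 equiv), iPr2NEt (3 equiv), CH2Cl2, 0 °C to rt
Reagents that add atoms: chloromethyl methyl ether, COCCl
Why: Double O-alkylation of the phenols with an α-chloro ether (Williamson-type MOM protection) is routine, and the MOM ethers tolerate lithium amides, acidify the ring proton next to bromine and leave again in dilute acid.

Step 2
Reactants: 3 4-methylpent-3-enoic acid
Product: 5 N-methoxy-N,4-dimethylpent-3-enamide, via acylimidazole 4 (not isolated)
Conditions: 1,1'-carbonyldiimidazole (1.1 equiv), CH2Cl2, 0 °C to rt; then MeNH(OMe)·HCl (1.2 equiv), rt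
Reagents that add atoms: N,O-dimethylhydroxylamine hydrochloride, CNOC.Cl
Why: Activation of the acid as its imidazolide followed by aminolysis (Weinreb amide formation) needs no added base, so the β,γ-double bond should stay out of conjugation.

Step 3
Reactants: 6 3-bromofuran; 5 N-methoxy-N,4-dimethylpent-3-enamide
Product: 8 1-(furan-3-yl)-4-methylpent-3-en-1-one, via 3-furyllithium 7 (not isolated)
Conditions: nBuLi (1.05 equiv), Et2O, −78 °C; then 5, THF, −78 °C; AcOH quench at −78 °C
Reagents that add atoms: none
Why: Bromine–lithium exchange at −78 °C gives the 3-lithiofuran before it can equilibrate to the 2-lithio isomer, the Weinreb ketone synthesis stops at the ketone, and the cold acidic quench keeps the double bond in the β,γ-position.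

Step 4
Reactants: 8 1-(furan-3-yl)-4-methylpent-3-en-1-one
Product: 9 (R)-1-(furan-3-yl)-4-methylpent-3-en-1-ol
Conditions: (+)-Ipc2BCl (1.4 equiv), THF, −25 °C; then HN(CH2CH2OH)2, Et2O, rt
Reagents that add atoms: none
Why: Asymmetric reduction with B-chlorodiisopinocampheylborane transfers the β-hydride of one isopinocampheyl group through a boat-like six-membered transition state in which the flat furyl ring acts as the large group and the CH2 chain faces the pinane methyl, so the (+)-reagent, made from (−)-α-pinene, should set C1' as R, as it does with aryl n-alkyl ketones.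

Step 5
Reactants: 9 (R)-1-(furan-3-yl)-4-methylpent-3-en-1-ol
Product: 10 (R)-tert-butyl[1-(furan-3-yl)-4-methylpent-3-enyloxy]dimethylsilane
Conditions: tBuMe2SiCl (1.2 equiv), imidazole (2.5 equiv), DMF, rt
Reagents that add atoms: tert-butyldimethylsilyl chloride, CC(C)(C)[Si](C)(C)Cl
Why: Imidazole-promoted silylation of a secondary alcohol breaks no bond at C1', and the silyl ether has no acidic proton and withstands the lithium amide of step 6.

Step 6
Reactants: 2 2-bromo-1,4-bis(methoxymethoxy)benzene; 10 (R)-tert-butyl[1-(furan-3-yl)-4-methylpent-3-enyloxy]dimethylsilane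
Product: 13 tert-butyl{(1R)-1-[5,8-bis(methoxymethoxy)-1,4-dihydro-1,4-epoxynaphthalen-2-yl]-4-methylpent-3-enyloxy}dimethylsilane (both bridgehead diastereomers), via aryllithium 11 (not isolated), via aryne 12 (not isolated)
Conditions: 10 (1 equiv), 2 (2.5 equiv), THF, −78 °C; LiN(iPr)2 (2.7 equiv) dropwise; −78 °C to rt
Reagents that add atoms: none
Why: LiN(iPr)2 takes the C3 proton of 2, which is acidified by both the bromine and the adjacent MOM ether, and aryllithium 11 loses LiBr on warming to give aryne 12. The strained, electrophilic triple bond then adds suprafacially across C2 and C5 of furan 10 in a concerted [4+2] cycloaddition that makes C1–C8a and C4–C4a at once, which is the well-known aryne Diels–Alder capture of 3,6-dialkoxybenzynes by furans. Ring B closes as a six-membered carbocycle by intermolecular cycloaddition of the four furan carbons onto the two aryne carbons, and the furan oxygen remains as a 1,4-bridge. The two bridgehead centres are new but uncontrolled, because the remote C1' centre hardly distinguishes the furan faces; both diastereomers are accepted since step 7 erases these centres, and C1' itself is not touched. No regiocontrol is needed, because 12 carries the same MOM ether on each side of the triple bond and both orientations give one constitution. The step needs chemoselectivity for the furan diene over an ene reaction at the prenyl group and over addition of HN(iPr)2, which rests on the high reactivity of furans as aryne traps and is supported by using 2 and the base in excess over 10.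

Step 7
Reactants: 13 tert-butyl{(1R)-1-[5,8-bis(methoxymethoxy)-1,4-dihydro-1,4-epoxynaphthalen-2-yl]-4-methylpent-3-enyloxy}dimethylsilane
Product: 16 (R)-2-[1-(tert-butyldimethylsilyloxy)-4-methylpent-3-enyl]-5,8-bis(methoxymethoxy)naphthalene-1,4-dione, via 2-substituted naphthol 14 (not isolated), via 3-substituted naphthol 15 (not isolated)
Conditions: [Rh(cod)Cl]2 (2.5 mol %), THF, 60 °C; then in the same flask acetone, aq KH2PO4, (KSO3)2NO (2.5 equiv), 0 °C to rt
Reagents that add atoms: potassium nitrosodisulfonate (KSO3)2NO, [K+].[K+].[O]N(S(=O)(=O)[O-])S(=O)(=O)[O-]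
Why: Monovalent rhodium inserts into a bridgehead C–O bond and β-hydride elimination with tautomerisation gives the 1-naphthols (the known neutral isomerisation of 7-oxabenzonorbornadienes), after which the Teuber oxidation places oxygen on the free para carbon of either naphthol, so 14 and 15 converge on one quinone because ring A is symmetrical, and C1' takes no part.

Step 8
Reactants: 16 (R)-2-[1-(tert-butyldimethylsilyloxy)-4-methylpent-3-enyl]-5,8-bis(methoxymethoxy)naphthalene-1,4-dione
Product: 17 shikonin, (R)-5,8-dihydroxy-2-(1-hydroxy-4-methylpent-3-enyl)naphthalene-1,4-dione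
Conditions: aq HCl (2 mol/L), THF, rt, argon, dark
Reagents that add atoms: none
Why: Acid hydrolysis of the two aryl MOM acetals (helped by the hydrogen bond each freed phenol forms to its peri carbonyl) and of the silyl ether cleaves only O–CH2 and O–Si bonds, so the C1'–O bond and its R configuration should be retained.

Step 9
Reactants: 18 3-hydroxy-3-methylbutanoic acid
Product: 19 3-acetoxy-3-methylbutanoic acid
Conditions: Ac2O (3 equiv), pyridine, 4-(dimethylamino)pyridine (10 mol %), CH2Cl2, rt; then H2O
Reagents that add atoms: acetic anhydride, CC(=O)OC(C)=O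
Why: Nucleophilic catalysis by 4-(dimethylamino)pyridine makes acetylation of a tertiary alcohol practical, and the aqueous quench hydrolyses any mixed anhydride at the carboxyl group.

Step 10
Reactants: 17 shikonin; 19 3-acetoxy-3-methylbutanoic acid
Product: 20 (R)-1-(5,8-dihydroxy-1,4-dioxo-1,4-dihydronaphthalen-2-yl)-4-methylpent-3-enyl 3-acetoxy-3-methylbutanoate
Conditions: 19 (1.5 equiv), N,N'-dicyclohexylcarbodiimide (1.5 equiv), 4-(dimethylamino)pyridine (0.2 equiv), CH2Cl2, 0 °C to rt
Reagents that add atoms: none
Why: In this Steglich esterification both phenols are held in strong hydrogen bonds to the quinone carbonyls and are poor nucleophiles, so the activated acid should acylate only the C1' alcohol, with retention because the C1'–O bond is not broken.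

Compound list
1 | bromohydroquinone (2-bromobenzene-1,4-diol) | Oc1ccc(O)c(Br)c1 | starting material
2 | 2-bromo-1,4-bis(methoxymethoxy)benzene | COCOc1ccc(OCOC)c(Br)c1 | intermediate
3 | 4-methylpent-3-enoic acid | CC(C)=CCC(=O)O | starting material
4 | 1-(imidazol-1-yl)-4-methylpent-3-en-1-one | CC(C)=CCC(=O)n1ccnc1 | intermediate
5 | N-methoxy-N,4-dimethylpent-3-enamide | CC(C)=CCC(=O)N(C)OC | intermediate
6 | 3-bromofuran | Brc1ccoc1 | starting material
7 | furan-3-yllithium | [Li]c1ccoc1 | intermediate
8 | 1-(furan-3-yl)-4-methylpent-3-en-1-one | CC(C)=CCC(=O)c1ccoc1 | intermediate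
9 | (R)-1-(furan-3-yl)-4-methylpent-3-en-1-ol | CC(C)=CC[C@@H](O)c1ccoc1 | intermediate
10 | (R)-tert-butyl[1-(furan-3-yl)-4-methylpent-3-enyloxy]dimethylsilane | CC(C)=CC[C@@H](O[Si](C)(C)C(C)(C)C)c1ccoc1 | intermediate
11 | [2-bromo-3,6-bis(methoxymethoxy)phenyl]lithium | COCOc1ccc(OCOC)c(Br)c1[Li] | intermediate
12 | 3,6-bis(methoxymethoxy)benzyne | COCOC1=CC=C(OCOC)C#C1 | intermediate
13 | tert-butyl{(1R)-1-[5,8-bis(methoxymethoxy)-1,4-dihydro-1,4-epoxynaphthalen-2-yl]-4-methylpent-3-enyloxy}dimethylsilane, mixture of the two bridgehead diastereomers | COCOc1ccc(OCOC)c2c1C1OC2C=C1[C@H](O[Si](C)(C)C(C)(C)C)CC=C(C)C | intermediate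
14 | (R)-2-[1-(tert-butyldimethylsilyloxy)-4-methylpent-3-enyl]-5,8-bis(methoxymethoxy)naphthalen-1-ol | COCOc1ccc(OCOC)c2c(O)c([C@H](O[Si](C)(C)C(C)(C)C)CC=C(C)C)ccc12 | intermediate
15 | (R)-3-[1-(tert-butyldimethylsilyloxy)-4-methylpent-3-enyl]-5,8-bis(methoxymethoxy)naphthalen-1-ol | COCOc1ccc(OCOC)c2c(O)cc([C@H](O[Si](C)(C)C(C)(C)C)CC=C(C)C)cc12 | intermediate
16 | (R)-2-[1-(tert-butyldimethylsilyloxy)-4-methylpent-3-enyl]-5,8-bis(methoxymethoxy)naphthalene-1,4-dione | COCOc1ccc(OCOC)c2c1C(=O)C=C([C@H](O[Si](C)(C)C(C)(C)C)CC=C(C)C)C2=O | intermediate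
17 | shikonin, (R)-5,8-dihydroxy-2-(1-hydroxy-4-methylpent-3-enyl)naphthalene-1,4-dione | CC(C)=CC[C@@H](O)C1=CC(=O)c2c(O)ccc(O)c2C1=O | intermediate
18 | 3-hydroxy-3-methylbutanoic acid | CC(C)(O)CC(=O)O | starting material
19 | 3-acetoxy-3-methylbutanoic acid | CC(=O)OC(C)(C)CC(=O)O | intermediate
20 | (R)-1-(5,8-dihydroxy-1,4-dioxo-1,4-dihydronaphthalen-2-yl)-4-methylpent-3-enyl 3-acetoxy-3-methylbutanoate | CC(=O)OC(C)(C)CC(=O)O[C@H](CC=C(C)C)C1=CC(=O)c2c(O)ccc(O)c2C1=O | target

Total step count: 10.
Longest linear sequence: 8 steps (steps 2, 3, 4, 5, 6, 7, 8 and 10, from 3 to 20).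

Steps most likely to fail

Step 6. The aryne may be consumed by addition of diisopropylamine or its lithium amide, and the furan may be metalated at C2, so the limiting furan would be converted only in part. The fallback releases the aryne by halogen–metal exchange in an amine-free flask.
- It sets out from 2. Lithiation with LiN(iPr)2 at −90 °C, where 11 persists, and quenching with iodine would give 2-bromo-3-iodo-1,4-bis(methoxymethoxy)benzene F1, which is purified free of amine.
- Slow addition of nBuLi to F1 and 10 in toluene–THF at −78 °C would trigger the fast iodine–lithium exchange. This regenerates 11 and then 12 with only the furan present as a partner.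
- The path comes back to the route at 13.

Step 7. Rhodium may insert only slowly at the trisubstituted bicyclic alkene. The nitroxyl radical may attack the ortho carbon, or may react sluggishly at the crowded para carbon of 15, while the electron-rich naphthols degrade in air. The fallback opens the bridge heterolytically and oxidises ionically to a masked quinone.
- It sets out from 13. The bridge would be ionised with a catalytic amount of CF3CO2H in CH2Cl2 at −20 °C. The peri MOM ether assists this opening, which does not depend on access of a metal to the alkene.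
- The resulting 14 and 15 would then be oxidised by a two-electron dearomatisation with PhI(OAc)2 (2.2 equiv) in MeOH at 0 °C, which delivers methanol twice to the para carbon.
- The products would be the quinone monoketals (R)-2-[1-(tert-butyldimethylsilyloxy)-4-methylpent-3-enyl]-4,4-dimethoxy-5,8-bis(methoxymethoxy)naphthalen-1(4H)-one F2 and its 3-substituted isomer (R)-3-[1-(tert-butyldimethylsilyloxy)-4-methylpent-3-enyl]-4,4-dimethoxy-5,8-bis(methoxymethoxy)naphthalen-1(4H)-one F3.
- Both ketals hydrolyse under the conditions of step 8 together with the MOM and silyl groups, so the path skips 16 and comes back at 17.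

Step 8. The freed C1' hydroxyl may cyclise onto the prenyl double bond under acid. Once the naphthazarin is unveiled, partial ionisation at C1' may also erode the configuration. The fallback changes the order of events so that no free C1' hydroxyl ever meets acid.
- It sets out from 16. Only the silyl ether is removed first, with HF·pyridine in THF at 0 °C, to give (R)-2-(1-hydroxy-4-methylpent-3-enyl)-5,8-bis(methoxymethoxy)naphthalene-1,4-dione F4.
- Steglich esterification of F4 with 19 would give (R)-1-[5,8-bis(methoxymethoxy)-1,4-dioxo-1,4-dihydronaphthalen-2-yl]-4-methylpent-3-enyl 3-acetoxy-3-methylbutanoate F5.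
- The phenolic MOM ethers are taken off last with NaHSO4 on SiO2 in CH2Cl2 at rt.
- The path skips 17 and comes back at 20.

Further compounds
F1 | step 6 | 2-bromo-3-iodo-1,4-bis(methoxymethoxy)benzene | COCOc1ccc(OCOC)c(Br)c1I
F2 | step 7 | (R)-2-[1-(tert-butyldimethylsilyloxy)-4-methylpent-3-enyl]-4,4-dimethoxy-5,8-bis(methoxymethoxy)naphthalen-1(4H)-one | COCOc1ccc(OCOC)c2c1C(=O)C([C@H](O[Si](C)(C)C(C)(C)C)CC=C(C)C)=CC2(OC)OC
F3 | step 7 | (R)-3-[1-(tert-butyldimethylsilyloxy)-4-methylpent-3-enyl]-4,4-dimethoxy-5,8-bis(methoxymethoxy)naphthalen-1(4H)-one | COCOc1ccc(OCOC)c2c1C(=O)C=C([C@H](O[Si](C)(C)C(C)(C)C)CC=C(C)C)C2(OC)OC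
F4 | step 8 | (R)-2-(1-hydroxy-4-methylpent-3-enyl)-5,8-bis(methoxymethoxy)naphthalene-1,4-dione | COCOc1ccc(OCOC)c2c1C(=O)C=C([C@H](O)CC=C(C)C)C2=O
F5 | step 8 | (R)-1-[5,8-bis(methoxymethoxy)-1,4-dioxo-1,4-dihydronaphthalen-2-yl]-4-methylpent-3-enyl 3-acetoxy-3-methylbutanoate | COCOc1ccc(OCOC)c2c1C(=O)C=C([C@H](OC(=O)CC(C)(C)OC(C)=O)CC=C(C)C)C2=O
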